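## The problem

Target 21 is a (2S)-configured 7-hydroxy-5-methoxy-4′-hydroxyflavanone whose C8 carries a nine-carbon chain, numbered here from s1 (the carbinol bound to C8) to s9 (the terminal ArCH2). In this chain s1 is a benzylic secondary alcohol (S), s3 a methine bearing a 4-hydroxyphenyl group (R), s4=s5 an E alkene, s7 a secondary alcohol (S), and s9 holds the second 4-hydroxyphenyl group. The chain meets the flavanone through one C8–s1 bond lying between two oxygen-bearing carbons (C7–OH and C8a–O1), so the junction is crowded and ring A is an electron-rich, phloroglucinol-type arene. None of the four stereocentres can be trusted to control another: C2 is alone on the heterocycle, s7 is cut off from s3 by the alkene, and s1 and s3 are 1,3-related with no heteroatom on s3 to guide a reagent. Each therefore has to come from a catalyst, a reagent or a building block. Several features are fragile: the flavanone opens to the 2′-hydroxychalcone in base and loses C2; the s1 carbinol ortho to a free phenol can ionise to an ortho-quinone methide with acid or heat and is easily re-oxidised; the s3–H bond is both benzylic and allylic, so the alkene can slip into conjugation; and six hydroxyl groups need masks that come off near neutrality. The enabling feature is that s1 sits on C8 ortho to the free C7 phenol, so at the aldehyde oxidation level it is a salicylaldehyde carbon, and s2–s5 with the aryl group on s3 is the skeleton of a 2-aryl-1,3-diene. Adding the aldehyde C–H bond across s2=s3 would make the s1–s2 bond and the s3 stereocentre in one operation.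

## Retrosynthesis

**21 from 20.** Only six O–Si bonds are cut. Carrying every hydroxyl as a tert-butyldimethylsilyl ether lets one buffered fluoride treatment end the synthesis without acid (danger to s1) or free base (danger to C2). The forward step must cleave a hindered benzylic silyl ether under these mild conditions.

**20 from 18 and 19.** The C2–aryl bond of ring B is cut, which returns the flavanone to a chromone. The neighbouring option, closing the flavanone from a chalcone, would put a base-labile stereocentre into the molecule early. The chromone is flat, has no C2 stereocentre and tolerates the basic and Lewis acidic steps before it. Chromone 18 lacks ring B and one stereocentre; 19 is the commercial boronic acid. The forward reaction has to choose the chromone face by catalyst control.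

**18 from 15 via 17 and 16.** The s1 C–H bond and two O–Si bonds are cut, which leads back to aryl ketone 15. Setting s1 by reduction after the chain is attached is preferred to bringing it in, because the key step delivers exactly this ketone. The C7 phenol is silylated first (16), since a free ortho-phenol would consume borane and deliver hydride without catalyst control. The new carbinol is silylated (18), since divalent palladium under air oxidises benzylic alcohols. The reduction must distinguish the ketone faces against a remote s3 centre and leave the chromone alone.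

**15 from 4 and 14.** The s1–s2 bond and the s3–H bond are cut. Neighbouring cuts were weighed:
- C8–s1 would need an aryl metal between two oxygens on a chromone.
- s2–s3 and s6–s7 lead to the longer roads discussed below.
- s3–s4 is kept as the fallback.

The chosen cut divides the molecule into the finished flavonoid nucleus 4 and the complete chain 14, which holds one stereocentre only. It forms no stoichiometric by-product and uses the target's own phenol as the directing group. The forward reaction must add acyl to the CH2 terminus and hydrogen to the aryl-bearing carbon of the diene, with control of the new s3 centre.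

**14 from 7 and 13.** The s3–s4 single bond between the two alkenes is cut (Suzuki–Miyaura coupling). Against methylenation of an enone or enyne cross-metathesis, this cut takes the E geometry unchanged from the alkenylboronate and joins two fragments of similar size. Enol triflate 7 must be used fresh.

**13 from 10 via 12 and 11.** The C–B and C–H bonds of the alkenylboronate are cut back to the terminal alkyne 12 (syn hydroboration can give only the E isomer). The s6–s7 bond is then cut to aldehyde 10 and a propargyl nucleophile. This places the single stereocentre of the chain, s7, in a catalytic carbonyl addition. Aldehyde 10 comes from ester 9 and commercial 8.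

**7 from 5 via 6.** The enol C–O bond is cut back to the methyl ketone. Nothing but silylation and enolate triflation is asked.

**4 from 1 via 3.** The C8–CHO bond is cut (ortho-formylation of the phenol), then the pyranone ring is opened to acetophenone 1 and a one-carbon unit. In 1 the methoxy group is already in place and only the 2′-hydroxyl is ortho to the acyl group, so ring closure is unambiguous. The forward formylation must choose C8 over C6.

## Roads not taken

**Alternative 1: chirality transfer from a secondary allylboronate (cut at s6–s7).** The forward key step would activate the secondary allylic pinacol boronate A2 (boron on s4, terminal vinyl group s5=s6, ring A as a 2,6-bis(methoxymethoxy)-4-methoxyphenyl group, s1 as silyl ether) with n-BuLi and trifluoroacetic anhydride in the borinic ester manner and add it to aldehyde 10. A chair transition state with the s3 side chain equatorial would pass the (R) configuration of s4 on to (S) at s7 and give the E s4=s5 alkene in homoallylic alcohol A1.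
- Merits: the reaction type is well understood, one step sets both s7 and the alkene geometry, and it shares aldehyde 10 with the chosen route.
- Weak points: A2 needs three stereocentres (s1, s3 and the boron-bearing s4, the last next to a diarylmethine-like carbon), and making it would take more steps than the whole of diene 14. The heterocycle is still missing in A1, so ring A must later be acylated, cyclised and arylated. The methoxymethyl groups then have to leave under acid beside an s1 benzylic ether on a trioxygenated ring.
- Comparison: in reliability of the key reaction this road is ahead, because step 11 has no close precedent. The chosen plan sets against that its convergence (fragments of two and six steps), a flavonoid core that is complete before the coupling, no acid-labile acetals, and a fallback by known chemistry that rejoins the route after four operations.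

**Alternative 2: late arylation of the chromone as the strategic step (cut at C2–aryl).** The forward key step adds boronic acid 19 to the fully elaborated chromone 18 with Pd(OCOCF3)2 and a chiral pyridine-oxazoline ligand, giving A3, which is the same compound as 20.
- Merits: C2 is set last, so it never meets base; the face is chosen by the catalyst; and the chromone is a sturdy spectator until then.
- Weak points: it is an endgame and does not say how the chain and its junction to ring A are made. It also places its risk (a poorly electrophilic, 5,7-dioxygenated, 8-substituted chromone) on the most advanced intermediate.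
- Comparison: on this bond the two roads are equal, because the chosen plan contains this reaction as step 15. Taken as the defining step it has the advantage of a reaction class already shown on chromones. The chosen plan sets against it an answer to the harder question, the s1–s3 region, and accepts the same late risk.

**Alternative 3: Claisen rearrangement of a diarylheptanoid allylic vinyl ether (cut at s2–s3).** The forward key step heats A5, the 1-arylvinyl ether of the s5 allylic alcohol of an (E)-1,7-diarylhept-1-ene-3,5-diol with (R) at s5 and (S) at s7. A chair with the s6 branch equatorial should transfer (R) at s5 to (R) at s3 and give the E s4=s5 alkene in aryl ketone A4.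
- Merits: the stereochemical course is predictable from the chair, the anti relation of the two oxygens at s5 and s7 is accessible by known aldol and reduction chemistry, and no metal is needed.
- Weak points: A5 is an α-aryl vinyl ether of a secondary alcohol with a 2,6-dioxygenated aryl group, reachable in practice only by methylenation of a very hindered benzoate. Its allylic C–O bond is cinnamylic and para-oxygenated, so ionisation can compete with the concerted path and erode the transfer. After A4 the pyranone still has to be built on a ring that now carries a deactivating acyl group, again with acid-labile acetals to remove.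
- Comparison: the Claisen step is more certain in its stereochemical outcome than the ligand-controlled hydride transfer of step 11. The chosen plan sets against this a single chain stereocentre in place of a stereodefined diol, a heterocycle present from the start, and a clearly shorter sequence.

Key step: step 11

Assumption: the senses of asymmetric induction quoted in steps 7, 13 and 15 follow the behaviour of simpler members of each substrate class and would be verified on a model before scale-up, the mirror-image ligand being used where needed. In step 11 the ligand enantiomer that gives the drawn configuration would be chosen by trial on a model before scale-up.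

## Route

Step 1
Reactants: 1 2′,4′-dihydroxy-6′-methoxyacetophenone
Product: 3 7-hydroxy-5-methoxy-4H-chromen-4-one, via enaminone 2 (not isolated)
Conditions: Me2NCH(OMe)2, toluene, 90 °C; then conc. HCl, CH2Cl2, 40 °C
Reagents that add atoms: N,N-dimethylformamide dimethyl acetal, COC(OC)N(C)C
Why: Condensation of the methyl ketone with the amide acetal gives the enaminone, and acid then drives conjugate addition of the 2′-hydroxyl (the only hydroxyl ortho to the acyl group) with loss of dimethylamine; this is the standard enaminone route to chromones.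

Step 2
Reactants: 3 7-hydroxy-5-methoxy-4H-chromen-4-one
Product: 4 7-hydroxy-5-methoxy-4-oxo-4H-chromene-8-carbaldehyde
Conditions: hexamethylenetetramine, CF3CO2H, 90 °C; then 3 M HCl, 60 °C
Reagents that add atoms: hexamethylenetetramine, C1N2CN3CN1CN(C2)C3; water, O
Why: Duff formylation: the iminium ion from hexamethylenetetramine attacks ortho to the phenol, and in 7-hydroxychromones the C7–C8 bond has the higher double-bond character, so C8 (also para to the methoxy group) should be preferred over C6; hydrolysis of the benzylic iminium gives the aldehyde.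

Step 3
Reactants: 5 4′-hydroxyacetophenone
Product: 6 4′-(tert-butyldimethylsilyloxy)acetophenone
Conditions: TBSCl, imidazole, DMF, rt
Reagents that add atoms: tert-butyldimethylsilyl chloride, CC(C)(C)[Si](C)(C)Cl
Why: Standard silylation of a phenol; the aryl silyl ether tolerates the amide base of the next step.

Step 4
Reactants: 6 4′-(tert-butyldimethylsilyloxy)acetophenone
Product: 7 1-[4-(tert-butyldimethylsilyloxy)phenyl]vinyl trifluoromethanesulfonate
Conditions: KN(SiMe3)2, THF, −78 °C; then PhNTf2, −78 → 0 °C
Reagents that add atoms: N-phenylbis(trifluoromethanesulfonimide), O=S(=O)(N(c1ccccc1)S(=O)(=O)C(F)(F)F)C(F)(F)F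
Why: The kinetic potassium enolate of the methyl ketone is trapped on oxygen by the triflimide (enol triflate formation); the product is used without storage.

Step 5
Reactants: 8 methyl 3-(4-hydroxyphenyl)propanoate
Product: 9 methyl 3-[4-(tert-butyldimethylsilyloxy)phenyl]propanoate
Conditions: TBSCl, imidazole, DMF, rt
Reagents that add atoms: tert-butyldimethylsilyl chloride, CC(C)(C)[Si](C)(C)Cl
Why: Standard silylation of a phenol.

Step 6
Reactants: 9 methyl 3-[4-(tert-butyldimethylsilyloxy)phenyl]propanoate
Product: 10 3-[4-(tert-butyldimethylsilyloxy)phenyl]propanal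
Conditions: i-Bu2AlH (1.05 equiv), CH2Cl2, −78 °C; aq. KNaC4H4O6
Reagents that add atoms: none
Why: Partial reduction of the methyl ester at low temperature stops at the tetrahedral aluminium hemiacetal, which releases the aldehyde on work-up.

Step 7
Reactants: 10 3-[4-(tert-butyldimethylsilyloxy)phenyl]propanal
Product: 11 (S)-1-[4-(tert-butyldimethylsilyloxy)phenyl]hex-5-yn-3-ol
Conditions: allenylSnBu3, (R)-BINOL (20 mol%), Ti(OiPr)4 (10 mol%), 4 Å MS, CH2Cl2, −20 °C
Reagents that add atoms: allenyltributylstannane, C=C=C[Sn](CCCC)(CCCC)CCCC
Why: Keck asymmetric propargylation: the allenylstannane adds in an SE2′ manner to the aldehyde bound to the BINOL titanate; the (R)-ligand should expose the Re face, which gives the (S)-carbinol at s7 (the propargyl group ranks above the arylethyl group).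

Step 8
Reactants: 11 (S)-1-[4-(tert-butyldimethylsilyloxy)phenyl]hex-5-yn-3-ol
Product: 12 tert-butyl{4-[(3S)-3-(tert-butyldimethylsilyloxy)hex-5-yn-1-yl]phenoxy}dimethylsilane
Conditions: TBSCl, imidazole, DMF, rt
Reagents that add atoms: tert-butyldimethylsilyl chloride, CC(C)(C)[Si](C)(C)Cl
Why: Standard silylation of an unhindered secondary alcohol; the s7 centre is not touched.

Step 9
Reactants: 12 tert-butyl{4-[(3S)-3-(tert-butyldimethylsilyloxy)hex-5-yn-1-yl]phenoxy}dimethylsilane
Product: 13 2-{(1E,4S)-4-(tert-butyldimethylsilyloxy)-6-[4-(tert-butyldimethylsilyloxy)phenyl]hex-1-en-1-yl}-4,4,5,5-tetramethyl-1,3,2-dioxaborolane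
Conditions: pinacolborane, Cp2Zr(H)Cl (10 mol%), Et3N (10 mol%), CH2Cl2, 40 °C
Reagents that add atoms: pinacolborane, B1OC(C)(C)C(C)(C)O1
Why: Zirconium-catalysed hydroboration of a terminal alkyne: syn addition of H–B places boron on the terminal carbon (s4) and can give only the E-alkenylboronate; silyl ethers are inert.

Step 10
Reactants: 13 the (E)-alkenyl pinacol boronate; 7 1-[4-(tert-butyldimethylsilyloxy)phenyl]vinyl trifluoromethanesulfonate
Product: 14 (3E,6S)-6-(tert-butyldimethylsilyloxy)-2,8-bis[4-(tert-butyldimethylsilyloxy)phenyl]octa-1,3-diene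
Conditions: Pd(PPh3)4 (5 mol%), K3PO4, 1,4-dioxane/H2O, 50 °C
Reagents that add atoms: none
Why: Suzuki–Miyaura coupling of an alkenylboronate with a 1-arylvinyl triflate on zerovalent palladium forms the s3–s4 bond with retention of the E geometry; aqueous phosphate at 50 °C should spare the aryl silyl ethers.

Step 11
Reactants: 4 7-hydroxy-5-methoxy-4-oxo-4H-chromene-8-carbaldehyde; 14 (3E,6S)-6-(tert-butyldimethylsilyloxy)-2,8-bis[4-(tert-butyldimethylsilyloxy)phenyl]octa-1,3-diene
Product: 15 8-{(3R,4E,7S)-7-(tert-butyldimethylsilyloxy)-3,9-bis[4-(tert-butyldimethylsilyloxy)phenyl]non-4-enoyl}-7-hydroxy-5-methoxy-4H-chromen-4-one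
Conditions: [Rh(cod)Cl]2 (5 mol%), DTBM-SEGPHOS (11 mol%, enantiomer chosen for (R) at s3), K3PO4 (20 mol%), ClCH2CH2Cl, 60 °C
Reagents that add atoms: none
Why: Proposed new method: the C7 phenoxide of 4, formed by K3PO4, binds monovalent rhodium and brings it to the aldehyde C–H bond, giving a five-membered acyl hydride chelate of trivalent rhodium that resists decarbonylation. Diene 14 binds through its less hindered 1,1-disubstituted terminus; hydride migration to the aryl-bearing carbon s3 places rhodium on the primary carbon s2, and acyl–s2 reductive elimination releases the ketone (the other order, acyl migration to s2 followed by C–H reductive elimination at s3 from the s3–s5 allyl hydride, forms the same bonds). The closest known reaction types are rhodium-catalysed hydroacylations of alkenes and 1,3-dienes with salicylaldehydes, linear-selective hydroacylations of 1,1-disubstituted alkenes that create a β-stereocentre, and cobalt-catalysed hydroacylations of 1,3-dienes; new here is anti-Markovnikov addition at a diene terminus joined to an enantioselective hydride transfer. No ring is closed. The s3 stereocentre (R) is set in the hydride transfer, whose face is chosen by the pocket of the chiral bisphosphine, which has to tell the aryl group from the alkenyl group on s3; s7 is too remote to matter. The step needs acyl on s2 and hydrogen on s3 (not branched or 1,4-addition) and an untouched E s4=s5 alkene: the competing allyl intermediate (hydride on s2) has a fully substituted and a secondary terminus, so its acyl reductive elimination should be slow while its formation is reversible, which should leave the primary alkyl channel to carry the turnover, and in that channel s4=s5 is never part of an allyl. The chromone enone and the silyl ethers are spectators under the weakly basic, anhydrous conditions.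

Step 12
Reactants: 15 the 8-acyl-7-hydroxychromone
Product: 16 8-{(3R,4E,7S)-7-(tert-butyldimethylsilyloxy)-3,9-bis[4-(tert-butyldimethylsilyloxy)phenyl]non-4-enoyl}-7-(tert-butyldimethylsilyloxy)-5-methoxy-4H-chromen-4-one
Conditions: TBSCl, imidazole, DMAP (cat.), DMF, rt
Reagents that add atoms: tert-butyldimethylsilyl chloride, CC(C)(C)[Si](C)(C)Cl
Why: Silylation of the acidic, chelated C7 phenol removes the only protic group before the borane reduction.

Step 13
Reactants: 16 the 7-silyloxy ketone
Product: 17 8-{(1S,3R,4E,7S)-1-hydroxy-7-(tert-butyldimethylsilyloxy)-3,9-bis[4-(tert-butyldimethylsilyloxy)phenyl]non-4-en-1-yl}-7-(tert-butyldimethylsilyloxy)-5-methoxy-4H-chromen-4-one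
Conditions: (R)-2-methyl-CBS-oxazaborolidine (0.5 equiv), catecholborane, toluene, −78 → −40 °C
Reagents that add atoms: none
Why: Corey–Bakshi–Shibata reduction: the ketone binds the oxazaborolidine boron anti to the larger, di-ortho-substituted aryl group and hydride comes from the coordinated borane, the (R)-catalyst giving the (S)-carbinol as with aryl alkyl ketones in general; the vinylogous ester carbonyl of the chromone and the alkene should not react with catecholborane at low temperature.

Step 14
Reactants: 17 the (1S)-benzylic alcohol
Product: 18 8-{(1S,3R,4E,7S)-1,7-bis(tert-butyldimethylsilyloxy)-3,9-bis[4-(tert-butyldimethylsilyloxy)phenyl]non-4-en-1-yl}-7-(tert-butyldimethylsilyloxy)-5-methoxy-4H-chromen-4-one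
Conditions: TBSOTf, 2,6-lutidine, CH2Cl2, −78 → 0 °C
Reagents that add atoms: tert-butyldimethylsilyl trifluoromethanesulfonate, CC(C)(C)[Si](C)(C)OS(=O)(=O)C(F)(F)F
Why: Silylation of the hindered benzylic alcohol with the silyl triflate under buffered conditions; the ether protects s1 against oxidation by divalent palladium under air in the next step.

Step 15
Reactants: 18 the pentasilylated chromone; 19 4-(tert-butyldimethylsilyloxy)phenylboronic acid
Product: 20 (2S)-8-{(1S,3R,4E,7S)-1,7-bis(tert-butyldimethylsilyloxy)-3,9-bis[4-(tert-butyldimethylsilyloxy)phenyl]non-4-en-1-yl}-7-(tert-butyldimethylsilyloxy)-2-[4-(tert-butyldimethylsilyloxy)phenyl]-5-methoxychroman-4-one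
Conditions: Pd(OCOCF3)2 (10 mol%), (R)-t-BuPyOx (12 mol%), NH4PF6 (30 mol%), H2O (5 equiv), ClCH2CH2Cl, 60 °C
Reagents that add atoms: none
Why: Palladium-catalysed asymmetric conjugate addition of an arylboronic acid to a chromone: the cationic aryl–palladium pyridine-oxazoline complex inserts the C2=C3 bond and the palladium enolate is protonated by water; the (R)-ligand should deliver the aryl group to the face that gives (2S), the mirror image of the sense of the (S)-ligand with cyclic enones.

Step 16
Reactants: 20 the hexasilyl ether
Product: 21 (2S)-8-[(1S,3R,4E,7S)-1,7-dihydroxy-3,9-bis(4-hydroxyphenyl)non-4-en-1-yl]-7-hydroxy-2-(4-hydroxyphenyl)-5-methoxychroman-4-one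
Conditions: Bu4NF, AcOH (1:1), THF, 0 °C → rt
Reagents that add atoms: none
Why: Fluoride cleaves the four aryl and two alkyl silyl ethers; buffering with acetic acid keeps the medium near neutral, so the flavanone should not open to the chalcone and the s1 carbinol should not ionise.

## Compound list

1 | 2′,4′-dihydroxy-6′-methoxyacetophenone | COc1cc(O)cc(O)c1C(C)=O | starting material
2 | (E)-3-(dimethylamino)-1-(2,4-dihydroxy-6-methoxyphenyl)prop-2-en-1-one | COc1cc(O)cc(O)c1C(=O)/C=C/N(C)C | intermediate (not isolated)
3 | 7-hydroxy-5-methoxy-4H-chromen-4-one | COc1cc(O)cc2c1C(=O)C=CO2 | intermediate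
4 | 7-hydroxy-5-methoxy-4-oxo-4H-chromene-8-carbaldehyde | COc1cc(O)c(C=O)c2c1C(=O)C=CO2 | intermediate
5 | 4′-hydroxyacetophenone | CC(=O)c1ccc(O)cc1 | starting material
6 | 4′-(tert-butyldimethylsilyloxy)acetophenone | CC(=O)c1ccc(O[Si](C)(C)C(C)(C)C)cc1 | intermediate
7 | 1-[4-(tert-butyldimethylsilyloxy)phenyl]vinyl trifluoromethanesulfonate | C=C(OS(=O)(=O)C(F)(F)F)c1ccc(O[Si](C)(C)C(C)(C)C)cc1 | intermediate
8 | methyl 3-(4-hydroxyphenyl)propanoate | COC(=O)CCc1ccc(O)cc1 | starting material
9 | methyl 3-[4-(tert-butyldimethylsilyloxy)phenyl]propanoate | COC(=O)CCc1ccc(O[Si](C)(C)C(C)(C)C)cc1 | intermediate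
10 | 3-[4-(tert-butyldimethylsilyloxy)phenyl]propanal | O=CCCc1ccc(O[Si](C)(C)C(C)(C)C)cc1 | intermediate
11 | (S)-1-[4-(tert-butyldimethylsilyloxy)phenyl]hex-5-yn-3-ol | C#CC[C@@H](O)CCc1ccc(O[Si](C)(C)C(C)(C)C)cc1 | intermediate
12 | tert-butyl{4-[(3S)-3-(tert-butyldimethylsilyloxy)hex-5-yn-1-yl]phenoxy}dimethylsilane | C#CC[C@@H](O[Si](C)(C)C(C)(C)C)CCc1ccc(O[Si](C)(C)C(C)(C)C)cc1 | intermediate
13 | 2-{(1E,4S)-4-(tert-butyldimethylsilyloxy)-6-[4-(tert-butyldimethylsilyloxy)phenyl]hex-1-en-1-yl}-4,4,5,5-tetramethyl-1,3,2-dioxaborolane | CC1(C)OB(/C=C/C[C@@H](O[Si](C)(C)C(C)(C)C)CCc2ccc(O[Si](C)(C)C(C)(C)C)cc2)OC1(C)C | intermediate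
14 | (3E,6S)-6-(tert-butyldimethylsilyloxy)-2,8-bis[4-(tert-butyldimethylsilyloxy)phenyl]octa-1,3-diene | C=C(/C=C/C[C@@H](O[Si](C)(C)C(C)(C)C)CCc1ccc(O[Si](C)(C)C(C)(C)C)cc1)c1ccc(O[Si](C)(C)C(C)(C)C)cc1 | intermediate
15 | 8-{(3R,4E,7S)-7-(tert-butyldimethylsilyloxy)-3,9-bis[4-(tert-butyldimethylsilyloxy)phenyl]non-4-enoyl}-7-hydroxy-5-methoxy-4H-chromen-4-one | COc1cc(O)c(C(=O)C[C@H](/C=C/C[C@@H](O[Si](C)(C)C(C)(C)C)CCc3ccc(O[Si](C)(C)C(C)(C)C)cc3)c3ccc(O[Si](C)(C)C(C)(C)C)cc3)c2c1C(=O)C=CO2 | intermediate
16 | 7-O-tert-butyldimethylsilyl ether of 15 | COc1cc(O[Si](C)(C)C(C)(C)C)c(C(=O)C[C@H](/C=C/C[C@@H](O[Si](C)(C)C(C)(C)C)CCc3ccc(O[Si](C)(C)C(C)(C)C)cc3)c3ccc(O[Si](C)(C)C(C)(C)C)cc3)c2c1C(=O)C=CO2 | intermediate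
17 | 8-{(1S,3R,4E,7S)-1-hydroxy-7-(tert-butyldimethylsilyloxy)-3,9-bis[4-(tert-butyldimethylsilyloxy)phenyl]non-4-en-1-yl}-7-(tert-butyldimethylsilyloxy)-5-methoxy-4H-chromen-4-one | COc1cc(O[Si](C)(C)C(C)(C)C)c([C@@H](O)C[C@H](/C=C/C[C@@H](O[Si](C)(C)C(C)(C)C)CCc3ccc(O[Si](C)(C)C(C)(C)C)cc3)c3ccc(O[Si](C)(C)C(C)(C)C)cc3)c2c1C(=O)C=CO2 | intermediate
18 | s1-O-tert-butyldimethylsilyl ether of 17 | COc1cc(O[Si](C)(C)C(C)(C)C)c([C@@H](O[Si](C)(C)C(C)(C)C)C[C@H](/C=C/C[C@@H](O[Si](C)(C)C(C)(C)C)CCc3ccc(O[Si](C)(C)C(C)(C)C)cc3)c3ccc(O[Si](C)(C)C(C)(C)C)cc3)c2c1C(=O)C=CO2 | intermediate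
19 | 4-(tert-butyldimethylsilyloxy)phenylboronic acid | OB(O)c1ccc(O[Si](C)(C)C(C)(C)C)cc1 | starting material
20 | hexakis(tert-butyldimethylsilyl) ether of 21, (2S)-flavanone | COc1cc(O[Si](C)(C)C(C)(C)C)c([C@@H](O[Si](C)(C)C(C)(C)C)C[C@H](/C=C/C[C@@H](O[Si](C)(C)C(C)(C)C)CCc3ccc(O[Si](C)(C)C(C)(C)C)cc3)c3ccc(O[Si](C)(C)C(C)(C)C)cc3)c2c1C(=O)C[C@@H](c1ccc(O[Si](C)(C)C(C)(C)C)cc1)O2 | intermediate
21 | (2S)-8-[(1S,3R,4E,7S)-1,7-dihydroxy-3,9-bis(4-hydroxyphenyl)non-4-en-1-yl]-7-hydroxy-2-(4-hydroxyphenyl)-5-methoxychroman-4-one | COc1cc(O)c([C@@H](O)C[C@H](/C=C/C[C@@H](O)CCc2ccc(O)cc2)c2ccc(O)cc2)c2c1C(=O)C[C@@H](c1ccc(O)cc1)O2 | target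

## Step count and risk

Total: 16 steps. Longest linear sequence: 12 steps (8 to 21 through steps 5–10 and 11–16).

**Step 11 (key step, proposed new method).**
- Most likely to go wrong: hydride addition to the CH2 terminus in place of s3, which leads through the conjugated allyl to branched or 1,4-adducts. Behind that lie low facial selectivity at s3, decarbonylation of the acyl rhodium, and rhodium hydride-mediated migration of s4=s5 into conjugation with the aryl group.
- Fallback by known chemistry: it sets out from 4 and 13 and returns at 16. Aldehyde 4 is silylated (TBSCl, imidazole, DMF) to 7-(tert-butyldimethylsilyloxy)-5-methoxy-4-oxo-4H-chromene-8-carbaldehyde F1. Commercial 4-(tert-butyldimethylsilyloxy)benzaldehyde is taken by Takai iodo-olefination (CHI3, CrCl2, THF) to (E)-tert-butyl[4-(2-iodoethenyl)phenoxy]dimethylsilane F2. Nozaki–Hiyama–Kishi coupling of F1 with F2 (CrCl2, NiCl2 cat., DMF), which is selective for the aldehyde over the chromone, should give the racemic allylic alcohol 7-(tert-butyldimethylsilyloxy)-8-{(E)-1-hydroxy-3-[4-(tert-butyldimethylsilyloxy)phenyl]prop-2-en-1-yl}-5-methoxy-4H-chromen-4-one F3. MnO2 in CH2Cl2 oxidises it to the chalcone-type enone 7-(tert-butyldimethylsilyloxy)-8-{(E)-3-[4-(tert-butyldimethylsilyloxy)phenyl]prop-2-enoyl}-5-methoxy-4H-chromen-4-one F4. Hayashi–Miyaura 1,4-addition of boronate 13 to F4 ([RhCl(C2H4)2]2, the BINAP enantiomer that places the alkenyl group on the face giving (R) at s3, Et3N, dioxane/H2O, 40 °C) then forms the s3–s4 bond in place of the s1–s2 bond and gives 16.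

**Step 15.**
- Most likely to go wrong: slow insertion, because the 5,7-dioxygenated, 8-substituted chromone is a poor acceptor, so that protodeboronation of 19 overtakes it. Also possible are eroded facial selectivity next to the bulky C8 substituent and partial silyl loss through fluoride released from hexafluorophosphate.
- Fallback: it sets out from 18 and returns at 20. Copper-mediated 1,4-addition of 4-(tert-butyldimethylsilyloxy)phenylmagnesium bromide (CuBr·SMe2, Me3SiCl, THF, −78 °C, then aqueous work-up) is run without chiral control. Because s1, s3 and s7 are already fixed, the two C2 epimers are diastereomers, and 20 is separated by chromatography from its (2R)-epimer F5.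

**Step 13.**
- Most likely to go wrong: poor facial selectivity at a twisted, di-ortho-substituted aryl ketone, slow reduction, or competing reduction of the chromone.
- Fallback: it sets out from 16 and returns at 17. Unselective Luche reduction (NaBH4, CeCl3·7H2O, MeOH/THF, −40 °C) gives 17 together with its (1R)-epimer F6. The two are diastereomers and are separated by chromatography, and F6 is returned to 16 by Dess–Martin oxidation and reduced again.

**Step 16.**
- Most likely to go wrong: incomplete cleavage of the hindered benzylic silyl ether under buffered fluoride. If the conditions are then forced, epimerisation at C2 by ring opening or loss of the s1 configuration through an ortho-quinone methide can follow.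
- Fallback: it sets out from 17 and returns at 21. The s1 hydroxyl is protected as the more labile triethylsilyl ether (TESOTf, 2,6-lutidine, CH2Cl2, −78 °C) to give the s1-O-triethylsilyl analogue of 18, F7. The conjugate addition of step 15 is applied to F7 to give the s1-O-triethylsilyl analogue of 20, F8, and buffered Bu4NF/AcOH then removes all silyl groups under milder conditions to give 21.

**Step 2.**
- Most likely to go wrong: formylation at C6 or at both free positions.
- Fallback: it sets out from 3 and returns at 4. O-Allylation (allyl bromide, K2CO3, acetone) gives 7-(allyloxy)-5-methoxy-4H-chromen-4-one F9. Thermal Claisen rearrangement (N,N-diethylaniline, 190 °C), which in 7-allyloxychromones goes to C8, gives 8-allyl-7-hydroxy-5-methoxy-4H-chromen-4-one F10. Alkene isomerisation (RuHCl(CO)(PPh3)3, toluene, 80 °C) gives 7-hydroxy-5-methoxy-8-[(E)-prop-1-en-1-yl]-4H-chromen-4-one F11, and Lemieux–Johnson cleavage (OsO4 cat., NaIO4, 2,6-lutidine, dioxane/H2O) gives 4.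

## Further compounds

F1 | step 11 | 7-(tert-butyldimethylsilyloxy)-5-methoxy-4-oxo-4H-chromene-8-carbaldehyde | COc1cc(O[Si](C)(C)C(C)(C)C)c(C=O)c2c1C(=O)C=CO2
F2 | step 11 | (E)-tert-butyl[4-(2-iodoethenyl)phenoxy]dimethylsilane | I/C=C/c1ccc(O[Si](C)(C)C(C)(C)C)cc1
F3 | step 11 | racemic 7-(tert-butyldimethylsilyloxy)-8-{(E)-1-hydroxy-3-[4-(tert-butyldimethylsilyloxy)phenyl]prop-2-en-1-yl}-5-methoxy-4H-chromen-4-one | COc1cc(O[Si](C)(C)C(C)(C)C)c(C(O)/C=C/c3ccc(O[Si](C)(C)C(C)(C)C)cc3)c2c1C(=O)C=CO2
F4 | step 11 | 7-(tert-butyldimethylsilyloxy)-8-{(E)-3-[4-(tert-butyldimethylsilyloxy)phenyl]prop-2-enoyl}-5-methoxy-4H-chromen-4-one | COc1cc(O[Si](C)(C)C(C)(C)C)c(C(=O)/C=C/c3ccc(O[Si](C)(C)C(C)(C)C)cc3)c2c1C(=O)C=CO2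
F5 | step 15 | (2R)-epimer of 20 | COc1cc(O[Si](C)(C)C(C)(C)C)c([C@@H](O[Si](C)(C)C(C)(C)C)C[C@H](/C=C/C[C@@H](O[Si](C)(C)C(C)(C)C)CCc3ccc(O[Si](C)(C)C(C)(C)C)cc3)c3ccc(O[Si](C)(C)C(C)(C)C)cc3)c2c1C(=O)C[C@H](c1ccc(O[Si](C)(C)C(C)(C)C)cc1)O2
F6 | step 13 | (1R)-epimer of 17 at s1 | COc1cc(O[Si](C)(C)C(C)(C)C)c([C@H](O)C[C@H](/C=C/C[C@@H](O[Si](C)(C)C(C)(C)C)CCc3ccc(O[Si](C)(C)C(C)(C)C)cc3)c3ccc(O[Si](C)(C)C(C)(C)C)cc3)c2c1C(=O)C=CO2
F7 | step 16 | s1-O-triethylsilyl analogue of 18 | COc1cc(O[Si](C)(C)C(C)(C)C)c([C@@H](O[Si](CC)(CC)CC)C[C@H](/C=C/C[C@@H](O[Si](C)(C)C(C)(C)C)CCc3ccc(O[Si](C)(C)C(C)(C)C)cc3)c3ccc(O[Si](C)(C)C(C)(C)C)cc3)c2c1C(=O)C=CO2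
F8 | step 16 | s1-O-triethylsilyl analogue of 20 | COc1cc(O[Si](C)(C)C(C)(C)C)c([C@@H](O[Si](CC)(CC)CC)C[C@H](/C=C/C[C@@H](O[Si](C)(C)C(C)(C)C)CCc3ccc(O[Si](C)(C)C(C)(C)C)cc3)c3ccc(O[Si](C)(C)C(C)(C)C)cc3)c2c1C(=O)C[C@@H](c1ccc(O[Si](C)(C)C(C)(C)C)cc1)O2
F9 | step 2 | 7-(allyloxy)-5-methoxy-4H-chromen-4-one | COc1cc(OCC=C)cc2c1C(=O)C=CO2
F10 | step 2 | 8-allyl-7-hydroxy-5-methoxy-4H-chromen-4-one | COc1cc(O)c(CC=C)c2c1C(=O)C=CO2
F11 | step 2 | 7-hydroxy-5-methoxy-8-[(E)-prop-1-en-1-yl]-4H-chromen-4-one | COc1cc(O)c(/C=C/C)c2c1C(=O)C=CO2
A1 | alternative 1 | (E)-homoallylic alcohol with the complete chain on a 2,6-bis(methoxymethoxy)-4-methoxyphenyl ring A, s1 as silyl ether, s7 hydroxyl free | COc1cc(OCOC)c([C@@H](O[Si](C)(C)C(C)(C)C)C[C@H](/C=C/C[C@@H](O)CCc2ccc(O[Si](C)(C)C(C)(C)C)cc2)c2ccc(O[Si](C)(C)C(C)(C)C)cc2)c(OCOC)c1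
A2 | alternative 1 | secondary allylic pinacol boronate with boron on s4 (s1 S, s3 R, s4 R) | COc1cc(OCOC)c([C@@H](O[Si](C)(C)C(C)(C)C)C[C@H]([C@H](B2OC(C)(C)C(C)(C)O2)C=C)c2ccc(O[Si](C)(C)C(C)(C)C)cc2)c(OCOC)c1
A3 | alternative 2 | hexakis(tert-butyldimethylsilyl) ether of 21, identical with 20 | COc1cc(O[Si](C)(C)C(C)(C)C)c([C@@H](O[Si](C)(C)C(C)(C)C)C[C@H](/C=C/C[C@@H](O[Si](C)(C)C(C)(C)C)CCc3ccc(O[Si](C)(C)C(C)(C)C)cc3)c3ccc(O[Si](C)(C)C(C)(C)C)cc3)c2c1C(=O)C[C@@H](c1ccc(O[Si](C)(C)C(C)(C)C)cc1)O2
A4 | alternative 3 | 2,6-bis(methoxymethoxy)-4-methoxyphenyl ketone carrying the complete s2–s9 chain | COc1cc(OCOC)c(C(=O)C[C@H](/C=C/C[C@@H](O[Si](C)(C)C(C)(C)C)CCc2ccc(O[Si](C)(C)C(C)(C)C)cc2)c2ccc(O[Si](C)(C)C(C)(C)C)cc2)c(OCOC)c1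
A5 | alternative 3 | 1-arylvinyl ether of the s5 allylic alcohol (s5 R, s7 S) | C=C(O[C@@H](/C=C/c1ccc(O[Si](C)(C)C(C)(C)C)cc1)C[C@@H](O[Si](C)(C)C(C)(C)C)CCc1ccc(O[Si](C)(C)C(C)(C)C)cc1)c1c(OCOC)cc(OC)cc1OCOC
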